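**Retrosynthetic overview**

1. The seven-membered ring (C5–C6–C7=C8–C9–C10–C1) holds the only C=C of the target. C7=C8 is endocyclic, trisubstituted, allylic to the C6 carbinol and remote from both ring-fusion atoms, so the ring is opened there by a ring-closing-metathesis disconnection: 16 ⇒ diol 14 ⇒ diene 13. The two arms of 13 sit trans on C5 and C1 of the cyclopentane, so the trans ring fusion is fixed before the ring exists (a closure at C1 or C5 would deliver the cis-fused isomer).
2. 13 ⇒ aldehyde 12 (C6 by vinyl addition, relayed from C5 and the C4 hydroxyl) ⇒ ketone 9 (C4 by isopropyl addition anti to the C5 arm) ⇒ cis-diol 7.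
3. 7 ⇒ 5 ⇒ 3 + 4: one radical operation from a silicon tether on the C4 oxygen relays the single reagent-set stereocentre (C4–OH of 2, from CBS reduction of 1) to C5 and to the quaternary C1.
4. Ring order: cyclopentane bought with 1 → temporary oxasilolane ring (made in step 3, removed in step 5) → seven-membered ring last (step 12).

Key step: step 12

Remark: atoms are numbered as in daucanes (C1 quaternary ring-fusion carbon with CH3, C4 carbinol carbon with isopropyl, C5 ring-fusion CH, C6 ester carbinol, C7=C8(CH3), C9, C10); radical chain carriers and ruthenium alkylidenes are treated as mechanism and carry no compound numbers.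

**Route**

Step 1
Reactants: 1 3-methylcyclopent-2-en-1-one
Product: 2 (1S)-3-methylcyclopent-2-en-1-ol
Conditions: (R)-2-methyl-CBS-oxazaborolidine (0.1 equiv), catecholborane (1.5 equiv), toluene, −78 °C; MeOH, aq NaOH
Reagents that add atoms: none
Why: Corey–Bakshi–Shibata reduction; with the enone C=C flank as the large group, the (R)-catalyst should deliver hydride to the face that gives the (S)-alcohol, the only stereocentre set by a chiral reagent.

Step 2
Reactants: 2 (1S)-3-methylcyclopent-2-en-1-ol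
Product: 3 (bromomethyl)dimethyl{[(1S)-3-methylcyclopent-2-en-1-yl]oxy}silane
Conditions: (bromomethyl)chlorodimethylsilane (1.1 equiv), Et3N, DMAP (cat.), CH2Cl2, 0 °C
Reagents that add atoms: (bromomethyl)chlorodimethylsilane, C[Si](C)(Cl)CBr
Why: O-silylation of the allylic alcohol (installation of the Nishiyama–Stork tether); no stereocentre is touched.

Step 3
Reactants: 3 (bromomethyl)dimethyl{[(1S)-3-methylcyclopent-2-en-1-yl]oxy}silane; 4 but-3-en-2-one
Product: 5 4-[(3aR,4R,6aS)-2,2,4-trimethylhexahydro-2H-cyclopenta[d][1,2]oxasilol-4-yl]butan-2-one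
Conditions: Bu3SnH (1.2 equiv, syringe pump), AIBN (0.1 equiv), 4 (6 equiv), benzene (0.02 M), 80 °C
Reagents that add atoms: none
Why: Nishiyama–Stork silicon-tethered radical cyclisation coupled to a Giese addition; the α-silyl radical can reach C5 only on the face of the C4–O tether (5-exo-trig, cis-fused oxasilolane, sets C5), and the tertiary C1 radical of the bicyclo[3.3.0] framework should add to 4 from the convex face anti to the new C5–C6 bond (sets quaternary C1) before hydrogen transfer from the stannane.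

Step 4
Reactants: 5 4-[(3aR,4R,6aS)-2,2,4-trimethylhexahydro-2H-cyclopenta[d][1,2]oxasilol-4-yl]butan-2-one
Product: 6 (3aR,4S,6aS)-2,2,4-trimethyl-4-(3-methylbut-3-en-1-yl)hexahydro-2H-cyclopenta[d][1,2]oxasilole
Conditions: Ph3PCH3Br (1.5 equiv), KOtBu (1.4 equiv), THF, 0 °C to rt
Reagents that add atoms: methyltriphenylphosphonium bromide, C[P+](c1ccccc1)(c1ccccc1)c1ccccc1.[Br-]
Why: Wittig methylenation of the unhindered methyl ketone; the alkoxysilane and the stereocentres are not affected (the C1 descriptor changes only through CIP priorities).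

Step 5
Reactants: 6 (3aR,4S,6aS)-2,2,4-trimethyl-4-(3-methylbut-3-en-1-yl)hexahydro-2H-cyclopenta[d][1,2]oxasilole
Product: 7 (1S,2S,3S)-2-(hydroxymethyl)-3-methyl-3-(3-methylbut-3-en-1-yl)cyclopentan-1-ol
Conditions: H2O2 (30% aq), KF, KHCO3, THF/MeOH 1:1, 40 °C
Reagents that add atoms: hydrogen peroxide, OO
Why: Tamao–Fleming oxidation; peroxide attack at the alkoxy-activated silicon and 1,2-shift of C6 from Si to O with retention turn C6–Si into C6–OH and free the C4 hydroxyl, removing the temporary ring without touching C1, C4 or C5.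

Step 6
Reactants: 7 (1S,2S,3S)-2-(hydroxymethyl)-3-methyl-3-(3-methylbut-3-en-1-yl)cyclopentan-1-ol
Product: 8 (1S,2S,3S)-2-({[tert-butyl(dimethyl)silyl]oxy}methyl)-3-methyl-3-(3-methylbut-3-en-1-yl)cyclopentan-1-ol
Conditions: TBSCl (1.05 equiv), imidazole, CH2Cl2, −20 to 0 °C
Reagents that add atoms: tert-butyl(chloro)dimethylsilane, CC(C)(C)[Si](C)(C)Cl
Why: Chemoselective silylation of the primary hydroxyl in the presence of the more hindered secondary one (steric differentiation by the bulky chlorosilane).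

Step 7
Reactants: 8 (1S,2S,3S)-2-({[tert-butyl(dimethyl)silyl]oxy}methyl)-3-methyl-3-(3-methylbut-3-en-1-yl)cyclopentan-1-ol
Product: 9 (2S,3S)-2-({[tert-butyl(dimethyl)silyl]oxy}methyl)-3-methyl-3-(3-methylbut-3-en-1-yl)cyclopentan-1-one
Conditions: Dess–Martin periodinane (1.3 equiv), CH2Cl2, 0 °C to rt
Reagents that add atoms: none
Why: Dess–Martin oxidation under neutral conditions, which should neither epimerise the α-stereocentre C5 nor eliminate the β-silyloxy group.

Step 8
Reactants: 9 (2S,3S)-2-({[tert-butyl(dimethyl)silyl]oxy}methyl)-3-methyl-3-(3-methylbut-3-en-1-yl)cyclopentan-1-one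
Product: 10 (1R,2S,3S)-2-({[tert-butyl(dimethyl)silyl]oxy}methyl)-3-methyl-3-(3-methylbut-3-en-1-yl)-1-(propan-2-yl)cyclopentan-1-ol
Conditions: iPrMgCl (2 equiv), anhydrous CeCl3 (2 equiv), THF, −78 °C; aq NH4Cl
Reagents that add atoms: isopropylmagnesium chloride, CC(C)[Mg]Cl
Why: Organocerium (Imamoto) 1,2-addition; the weakly basic reagent should attack the C4 carbonyl anti to the adjacent C5 silyloxymethyl arm, giving (R)-C4 with the hydroxyl cis to that arm, while enolisation, β-elimination and β-hydride reduction are suppressed.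

Step 9
Reactants: 10 (1R,2S,3S)-2-({[tert-butyl(dimethyl)silyl]oxy}methyl)-3-methyl-3-(3-methylbut-3-en-1-yl)-1-(propan-2-yl)cyclopentan-1-ol
Product: 11 (1R,2S,3S)-2-(hydroxymethyl)-3-methyl-3-(3-methylbut-3-en-1-yl)-1-(propan-2-yl)cyclopentan-1-ol
Conditions: TBAF (1.2 equiv), THF, 0 °C to rt
Reagents that add atoms: none
Why: Fluoride-mediated cleavage of the primary silyl ether; the tertiary alcohol and the olefin are inert.

Step 10
Reactants: 11 (1R,2S,3S)-2-(hydroxymethyl)-3-methyl-3-(3-methylbut-3-en-1-yl)-1-(propan-2-yl)cyclopentan-1-ol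
Product: 12 (1R,2R,5S)-2-hydroxy-5-methyl-5-(3-methylbut-3-en-1-yl)-2-(propan-2-yl)cyclopentane-1-carbaldehyde
Conditions: TEMPO (0.1 equiv), PhI(OAc)2 (1.1 equiv), CH2Cl2, rt
Reagents that add atoms: none
Why: TEMPO/hypervalent-iodine oxidation, selective for the primary alcohol; the formyl group on C5 is trans to both the isopropyl and the butenyl arm, so the C5 configuration is also the thermodynamically preferred one.

Step 11
Reactants: 12 (1R,2R,5S)-2-hydroxy-5-methyl-5-(3-methylbut-3-en-1-yl)-2-(propan-2-yl)cyclopentane-1-carbaldehyde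
Product: 13 (1R,2S,3S)-2-[(1S)-1-hydroxyprop-2-en-1-yl]-3-methyl-3-(3-methylbut-3-en-1-yl)-1-(propan-2-yl)cyclopentan-1-ol
Conditions: vinylmagnesium bromide (3 equiv), THF, −78 °C; aq NH4Cl
Reagents that add atoms: vinylmagnesium bromide, C=C[Mg]Br
Why: Grignard addition to a β-hydroxy aldehyde; in the magnesium chelate between the C4 alkoxide and the formyl oxygen, and equally in the Felkin–Anh arrangement with the quaternary C1 as large group, the vinyl group should attack anti to C1 and set C6 as (S).

Step 12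
Reactants: 13 (1R,2S,3S)-2-[(1S)-1-hydroxyprop-2-en-1-yl]-3-methyl-3-(3-methylbut-3-en-1-yl)-1-(propan-2-yl)cyclopentan-1-ol
Product: 14 (3R,3aS,4S,8aS)-6,8a-dimethyl-3-(propan-2-yl)-1,2,3,3a,4,7,8,8a-octahydroazulene-3,4-diol
Conditions: Grubbs second-generation catalyst (5 mol%), CH2Cl2 (5 mM), 40 °C
Reagents that add atoms: none
Why: Ring-closing olefin metathesis: the ruthenium carbene should load on the monosubstituted vinyl group at C7, add intramolecularly across the 1,1-disubstituted C8=CH2 olefin to a ruthenacyclobutane and expel ethene, whose loss makes the closure irreversible. The closest known reaction type is RCM of 1,8-dienes with this catalyst class to trisubstituted cycloheptenes, including substrates with a free allylic hydroxyl and with the two arms on a trans-1,2-disubstituted cyclopentane. The seven-membered ring closes by forming the C7=C8 double bond itself ([2+2]/retro-[2+2]), and the ring size allows only the endocyclic Z geometry. No stereocentre is created; C1, C4, C5 and C6 are already in place and none is epimerisable under these neutral conditions. The step needs cyclisation to win over oligomerisation and over any other ring closure: high dilution and the trans-vicinal arms on C5 and C1 secure the first, and the absence of a third olefin secures the second.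

Step 13
Reactants: 14 (3R,3aS,4S,8aS)-6,8a-dimethyl-3-(propan-2-yl)-1,2,3,3a,4,7,8,8a-octahydroazulene-3,4-diol; 15 4-methoxybenzoyl chloride
Product: 16 (3R,3aS,4S,8aS)-3-hydroxy-6,8a-dimethyl-3-(propan-2-yl)-1,2,3,3a,4,7,8,8a-octahydroazulen-4-yl 4-methoxybenzoate
Conditions: 15 (1.3 equiv), Et3N, DMAP (0.2 equiv), CH2Cl2, 0 °C to rt
Reagents that add atoms: none
Why: DMAP-catalysed acyl transfer; the secondary allylic C6 hydroxyl should react while the tertiary C4 hydroxyl is too hindered, and no stereocentre is involved.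

**Compound list**

1 | 3-methylcyclopent-2-en-1-one | CC1=CC(=O)CC1 | starting material
2 | (1S)-3-methylcyclopent-2-en-1-ol | O[C@@H]1C=C(C)CC1 | intermediate
3 | (bromomethyl)dimethyl{[(1S)-3-methylcyclopent-2-en-1-yl]oxy}silane | BrC[Si](C)(C)O[C@@H]1C=C(C)CC1 | intermediate
4 | but-3-en-2-one (methyl vinyl ketone) | CC(=O)C=C | starting material
5 | 4-[(3aR,4R,6aS)-2,2,4-trimethylhexahydro-2H-cyclopenta[d][1,2]oxasilol-4-yl]butan-2-one | C[Si]1(C)C[C@H]2[C@@H](O1)CC[C@]2(C)CCC(C)=O | intermediate
6 | (3aR,4S,6aS)-2,2,4-trimethyl-4-(3-methylbut-3-en-1-yl)hexahydro-2H-cyclopenta[d][1,2]oxasilole | C[Si]1(C)C[C@H]2[C@@H](O1)CC[C@]2(C)CCC(C)=C | intermediate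
7 | (1S,2S,3S)-2-(hydroxymethyl)-3-methyl-3-(3-methylbut-3-en-1-yl)cyclopentan-1-ol | OC[C@H]1[C@@H](O)CC[C@]1(C)CCC(C)=C | intermediate
8 | (1S,2S,3S)-2-({[tert-butyl(dimethyl)silyl]oxy}methyl)-3-methyl-3-(3-methylbut-3-en-1-yl)cyclopentan-1-ol | CC(C)(C)[Si](C)(C)OC[C@H]1[C@@H](O)CC[C@]1(C)CCC(C)=C | intermediate
9 | (2S,3S)-2-({[tert-butyl(dimethyl)silyl]oxy}methyl)-3-methyl-3-(3-methylbut-3-en-1-yl)cyclopentan-1-one | CC(C)(C)[Si](C)(C)OC[C@H]1C(=O)CC[C@]1(C)CCC(C)=C | intermediate
10 | (1R,2S,3S)-2-({[tert-butyl(dimethyl)silyl]oxy}methyl)-3-methyl-3-(3-methylbut-3-en-1-yl)-1-(propan-2-yl)cyclopentan-1-ol | CC(C)(C)[Si](C)(C)OC[C@H]1[C@](O)(C(C)C)CC[C@]1(C)CCC(C)=C | intermediate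
11 | (1R,2S,3S)-2-(hydroxymethyl)-3-methyl-3-(3-methylbut-3-en-1-yl)-1-(propan-2-yl)cyclopentan-1-ol | OC[C@H]1[C@](O)(C(C)C)CC[C@]1(C)CCC(C)=C | intermediate
12 | (1R,2R,5S)-2-hydroxy-5-methyl-5-(3-methylbut-3-en-1-yl)-2-(propan-2-yl)cyclopentane-1-carbaldehyde | O=C[C@H]1[C@](O)(C(C)C)CC[C@]1(C)CCC(C)=C | intermediate
13 | (1R,2S,3S)-2-[(1S)-1-hydroxyprop-2-en-1-yl]-3-methyl-3-(3-methylbut-3-en-1-yl)-1-(propan-2-yl)cyclopentan-1-ol | C=C[C@H](O)[C@H]1[C@](O)(C(C)C)CC[C@]1(C)CCC(C)=C | intermediate
14 | (3R,3aS,4S,8aS)-6,8a-dimethyl-3-(propan-2-yl)-1,2,3,3a,4,7,8,8a-octahydroazulene-3,4-diol | O[C@H]1C=C(C)CC[C@@]2(C)CC[C@@](O)(C(C)C)[C@H]12 | intermediate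
15 | 4-methoxybenzoyl chloride | COc1ccc(C(=O)Cl)cc1 | starting material
16 | (3R,3aS,4S,8aS)-3-hydroxy-6,8a-dimethyl-3-(propan-2-yl)-1,2,3,3a,4,7,8,8a-octahydroazulen-4-yl 4-methoxybenzoate | COc1ccc(C(=O)O[C@H]2C=C(C)CC[C@@]3(C)CC[C@@](O)(C(C)C)[C@H]23)cc1 | target

**Step count and risks**

Total step count: 13. Longest linear sequence: 13 steps (1 → 16).

Steps most likely to fail:

Step 3. The α-silyl radical may be intercepted by the enone before it cyclises, the tertiary C1 radical may be reduced before it adds, or the enone may telomerise. The fallback sets out from 3 and replaces the hydride-mediated Giese step by an allyl-transfer chain without any hydride. Cyclisation–allylation with allyltributylstannane and AIBN should give (3aR,4R,6aS)-2,2,4-trimethyl-4-(prop-2-en-1-yl)hexahydro-2H-cyclopenta[d][1,2]oxasilole F1, with the same facial control at C5 and C1. Ozonolysis with PPh3 work-up gives the aldehyde F2, NaBH4 the alcohol F3, and I2/PPh3/imidazole the iodide F4. Copper-catalysed coupling of F4 with isopropenylmagnesium bromide (Li2CuCl4, THF, −20 °C) returns to the route at 6.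

Step 8. The ketone may be enolised with loss of the β-silanolate, reduced by β-hydride transfer from the isopropyl reagent, or attacked with poor facial selectivity. The fallback sets out from 9 and uses the sp2, β-hydrogen-free 2-propenyl nucleophile (isopropenylmagnesium bromide/CeCl3) to give the 2-propenyl analogue of 10, F5. The conditions of steps 9–12 then lead through the diol F6, the aldehyde F7, the triene diol F8 and, by ring-closing metathesis, the bicyclic diene diol F9. The only alternative small-ring closure in F8 would be a trans-fused bicyclo[3.3.0]octene. Chemoselective hydrogenation of the 1,1-disubstituted olefin of F9 (H2, RhCl(PPh3)3) in the presence of the trisubstituted ring olefin returns to the route at 14.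

Step 11. Competition between chelated and open transition states may erode the facial selectivity at the formyl group and give the C6 epimer. The fallback sets out from 12, accepts an unselective vinyl addition that gives 13 together with its C6 epimer F10, and sets C6 by hydride delivery instead of by C–C bond formation. Dess–Martin oxidation of the mixture converges on the vinyl ketone F11, and ring-closing metathesis gives the bicyclic enone F12. Hydroxyl-directed 1,2-reduction with Me4NBH(OAc)3 (intramolecular hydride delivery from the C4 alkoxyborohydride to the face of the C4 oxygen) returns to the route at 14.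

**Further compounds**

F1 | step 3 | (3aR,4R,6aS)-2,2,4-trimethyl-4-(prop-2-en-1-yl)hexahydro-2H-cyclopenta[d][1,2]oxasilole | C[Si]1(C)C[C@H]2[C@@H](O1)CC[C@]2(C)CC=C
F2 | step 3 | 2-[(3aR,4R,6aS)-2,2,4-trimethylhexahydro-2H-cyclopenta[d][1,2]oxasilol-4-yl]acetaldehyde | C[Si]1(C)C[C@H]2[C@@H](O1)CC[C@]2(C)CC=O
F3 | step 3 | 2-[(3aR,4R,6aS)-2,2,4-trimethylhexahydro-2H-cyclopenta[d][1,2]oxasilol-4-yl]ethan-1-ol | C[Si]1(C)C[C@H]2[C@@H](O1)CC[C@]2(C)CCO
F4 | step 3 | (3aR,4R,6aS)-4-(2-iodoethyl)-2,2,4-trimethylhexahydro-2H-cyclopenta[d][1,2]oxasilole | C[Si]1(C)C[C@H]2[C@@H](O1)CC[C@]2(C)CCI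
F5 | step 8 | 2-propenyl analogue of 10 (prop-1-en-2-yl in place of propan-2-yl on the carbinol carbon, same spatial arrangement) | CC(C)(C)[Si](C)(C)OC[C@H]1[C@](O)(C(C)=C)CC[C@]1(C)CCC(C)=C
F6 | step 8 | 2-propenyl analogue of diol 11 | OC[C@H]1[C@](O)(C(C)=C)CC[C@]1(C)CCC(C)=C
F7 | step 8 | 2-propenyl analogue of aldehyde 12 | O=C[C@H]1[C@](O)(C(C)=C)CC[C@]1(C)CCC(C)=C
F8 | step 8 | 2-propenyl analogue of diene diol 13 | C=C[C@H](O)[C@H]1[C@](O)(C(C)=C)CC[C@]1(C)CCC(C)=C
F9 | step 8 | 2-propenyl analogue of bicyclic diol 14 (3-(prop-1-en-2-yl)-6,8a-dimethyl-1,2,3,3a,4,7,8,8a-octahydroazulene-3,4-diol, ring stereochemistry as in 14) | O[C@H]1C=C(C)CC[C@@]2(C)CC[C@@](O)(C(C)=C)[C@H]12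
F10 | step 11 | C6 epimer of 13, (1R,2S,3S)-2-[(1R)-1-hydroxyprop-2-en-1-yl]-3-methyl-3-(3-methylbut-3-en-1-yl)-1-(propan-2-yl)cyclopentan-1-ol | C=C[C@@H](O)[C@H]1[C@](O)(C(C)C)CC[C@]1(C)CCC(C)=C
F11 | step 11 | 1-[(1R,2R,5S)-2-hydroxy-5-methyl-5-(3-methylbut-3-en-1-yl)-2-(propan-2-yl)cyclopentyl]prop-2-en-1-one | C=CC(=O)[C@H]1[C@](O)(C(C)C)CC[C@]1(C)CCC(C)=C
F12 | step 11 | (3R,3aR,8aS)-3-hydroxy-6,8a-dimethyl-3-(propan-2-yl)-2,3,3a,7,8,8a-hexahydroazulen-4(1H)-one | O=C1C=C(C)CC[C@@]2(C)CC[C@@](O)(C(C)C)[C@H]12
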